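Ring A is made rather than substituted. Its ether carbon C2 lies between C1–OH and C3–Br, and this 1,3-relationship is mapped onto the two carbonyl carbons of a symmetrical 2-aryloxycyclohexane-1,3-dione. An intramolecular Claisen condensation of methyl 6-(2,4-dibromophenoxy)-5-oxohexanoate, an open-chain keto ester that already carries ring B on the oxygen of the future C2, forms the C2–C3 bond and closes ring A in one operation. Afterwards one carbonyl is exchanged for the C3 bromine, the ring is aromatised, C5–Br is introduced by sterically controlled C–H borylation and C4–Br by bromination para to the C1 oxygen.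

Key step: step 3

Remark: the target is achiral. Ring A is numbered C1 (OH), C2 (OAr), C3 to C5 (Br), C6 (H); ring B is the 2,4-dibromophenyl ring. Selenide 9 is racemic and selenoxide 10 a mixture of diastereomers; both stereocentres disappear within the same step. Electrophilic bromination is not relied on for C5: the C2 ether oxygen is twisted out of conjugation by its two ortho neighbours, so C6 (ortho to the C1 oxygen) would be expected to react before C5.

Step 1
Reactants: 1 methyl 5-chloro-5-oxopentanoate; 2 trimethylsilyldiazomethane
Product: 4 methyl 6-bromo-5-oxohexanoate, via diazoketone 3 (not isolated)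
Conditions: TMSCHN2 (2 equiv), THF/MeCN 1:1, 0 °C to rt; then 48% aq HBr, 0 °C
Reagents that add atoms: hydrogen bromide, Br
Why: The acid chloride acylates the diazo carbon with loss of the silyl group as TMSCl (diazoketone synthesis of the Arndt–Eistert type), and HBr then protonates the diazo carbon so that bromide displaces N2 and gives the bromomethyl ketone regiospecifically, the ester being inert to both reagents.

Step 2
Reactants: 4 methyl 6-bromo-5-oxohexanoate; 5 2,4-dibromophenol
Product: 6 methyl 6-(2,4-dibromophenoxy)-5-oxohexanoate
Conditions: K2CO3, acetone, rt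
Reagents that add atoms: none
Why: Williamson ether synthesis, in which the weakly basic phenoxide of 5 displaces bromide from the activated alpha-bromo ketone by SN2 at room temperature without touching the ester.

Step 3
Reactants: 6 methyl 6-(2,4-dibromophenoxy)-5-oxohexanoate
Product: 7 2-(2,4-dibromophenoxy)cyclohexane-1,3-dione
Conditions: KOt-Bu (2.2 equiv), THF (0.05 M, slow addition of 6), 0 °C to rt; then 1 M HCl
Reagents that add atoms: none
Why: KOt-Bu reversibly forms the ketone and ester enolates, and the enolate at C6 of the chain (the aryloxy-bearing methylene, which is also the most acidic position) adds to the ester carbonyl and expels methoxide, forming the C2–C3 bond of ring A. This is an intramolecular Claisen condensation of the Dieckmann type, the standard route from 5-oxoalkanoates to cyclohexane-1,3-diones. Ring A closes in the 6-exo-trig mode. No stereocentre is formed, since 7 is achiral and largely enolised. The selectivity required is constitutional: the enolates at C4 and at the ester alpha-carbon could only close four-membered rings and revert, slow addition at high dilution suppresses intermolecular aldol and Claisen reactions, and deprotonation of the acidic dione by the second equivalent of base removes the product from all equilibria until the acidic quench.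

Step 4
Reactants: 7 2-(2,4-dibromophenoxy)cyclohexane-1,3-dione
Product: 8 3-bromo-2-(2,4-dibromophenoxy)cyclohex-2-en-1-one
Conditions: (COBr)2, DMF (cat.), CH2Cl2, 0 °C to rt
Reagents that add atoms: oxalyl bromide, O=C(Br)C(=O)Br
Why: Vilsmeier-type activation of the enol oxygen followed by conjugate addition–elimination of bromide gives the vinylogous acyl bromide; the two carbonyls of 7 are equivalent and the product has no enol OH left, so the exchange should stop after one carbonyl.

Step 5
Reactants: 8 3-bromo-2-(2,4-dibromophenoxy)cyclohex-2-en-1-one
Product: 12 3-bromo-2-(2,4-dibromophenoxy)phenol, via selenide 9 (not isolated), via selenoxide 10 (not isolated), via dienone 11 (not isolated)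
Conditions: LiN(SiMe3)2, THF, −78 °C; PhSeBr, −78 °C; then 30% H2O2, pyridine, CH2Cl2, 0 °C to rt
Reagents that add atoms: none
Why: Kinetic deprotonation at C6 and selenenylation of the cross-conjugated enolate, oxidation to the selenoxide and syn-elimination towards C5 (Reich selenoxide elimination) should give the 2,5-dienone, which tautomerises to the phenol; the stereocentres at C6 and selenium are transient and no electrophilic halogen is present that could attack the ring.

Step 6
Reactants: 12 3-bromo-2-(2,4-dibromophenoxy)phenol
Product: 13 1-bromo-2-(2,4-dibromophenoxy)-3-methoxybenzene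
Conditions: MeI, K2CO3, DMF, rt
Reagents that add atoms: iodomethane, CI
Why: Williamson O-methylation of the phenoxide (SN2 on MeI) masks the OH, which would otherwise steer borylation to C6, and provides the para-directing group for step 8.

Step 7
Reactants: 13 1-bromo-2-(2,4-dibromophenoxy)-3-methoxybenzene
Product: 15 1,5-dibromo-2-(2,4-dibromophenoxy)-3-methoxybenzene, via arylboronate 14 (not isolated)
Conditions: [Ir(OMe)(cod)]2 (1.5 mol%), 4,4'-di-tert-butyl-2,2'-bipyridine (3 mol%), B2pin2, THF, 80 °C; then CuBr2 (3 equiv), MeOH/H2O 1:1, 80 °C
Reagents that add atoms: copper dibromide, [Cu+2].[Br-].[Br-]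
Why: Iridium-catalysed C–H borylation is governed by sterics and should select C5 of ring A, the only C–H in the molecule without an ortho substituent, after which copper-mediated bromodeboronation exchanges the boronate for bromine while the aryl bromides are tolerated.

Step 8
Reactants: 15 1,5-dibromo-2-(2,4-dibromophenoxy)-3-methoxybenzene
Product: 16 1,2,3-tribromo-4-(2,4-dibromophenoxy)-5-methoxybenzene
Conditions: NBS, TFA (cat.), MeCN, rt
Reagents that add atoms: N-bromosuccinimide, O=C1CCC(=O)N1Br
Why: Electrophilic aromatic bromination, in which the C1 methoxy group is the only strong donor left and directs to its para position C4, while C6 is shielded by the O-methyl group turned towards it and ring B is too deactivated to compete.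

Step 9
Reactants: 16 1,2,3-tribromo-4-(2,4-dibromophenoxy)-5-methoxybenzene
Product: 17 3,4,5-tribromo-2-(2,4-dibromophenoxy)phenol
Conditions: BBr3, CH2Cl2, −78 °C to rt; then H2O
Reagents that add atoms: none
Why: Lewis acid-mediated O-demethylation, in which bromide attacks the methyl group of the boron-complexed aryl methyl ether, should leave the diaryl ether and all five C–Br bonds intact.

Compound list
1 | methyl 5-chloro-5-oxopentanoate | COC(=O)CCCC(=O)Cl | starting material
2 | trimethylsilyldiazomethane | C[Si](C)(C)C=[N+]=[N-] | starting material
3 | methyl 6-diazo-5-oxohexanoate | COC(=O)CCCC(=O)C=[N+]=[N-] | intermediate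
4 | methyl 6-bromo-5-oxohexanoate | COC(=O)CCCC(=O)CBr | intermediate
5 | 2,4-dibromophenol | Oc1ccc(Br)cc1Br | starting material
6 | methyl 6-(2,4-dibromophenoxy)-5-oxohexanoate | COC(=O)CCCC(=O)COc1ccc(Br)cc1Br | intermediate
7 | 2-(2,4-dibromophenoxy)cyclohexane-1,3-dione | O=C1CCCC(=O)C1Oc1ccc(Br)cc1Br | intermediate
8 | 3-bromo-2-(2,4-dibromophenoxy)cyclohex-2-en-1-one | O=C1CCCC(Br)=C1Oc1ccc(Br)cc1Br | intermediate
9 | 3-bromo-2-(2,4-dibromophenoxy)-6-(phenylselanyl)cyclohex-2-en-1-one (racemic) | O=C1C([Se]c2ccccc2)CCC(Br)=C1Oc1ccc(Br)cc1Br | intermediate
10 | 3-bromo-2-(2,4-dibromophenoxy)-6-(phenylseleninyl)cyclohex-2-en-1-one (diastereomer mixture) | O=C1C([Se](=O)c2ccccc2)CCC(Br)=C1Oc1ccc(Br)cc1Br | intermediate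
11 | 3-bromo-2-(2,4-dibromophenoxy)cyclohexa-2,5-dien-1-one | O=C1C=CCC(Br)=C1Oc1ccc(Br)cc1Br | intermediate
12 | 3-bromo-2-(2,4-dibromophenoxy)phenol | Oc1cccc(Br)c1Oc1ccc(Br)cc1Br | intermediate
13 | 1-bromo-2-(2,4-dibromophenoxy)-3-methoxybenzene | COc1cccc(Br)c1Oc1ccc(Br)cc1Br | intermediate
14 | 2-[3-bromo-4-(2,4-dibromophenoxy)-5-methoxyphenyl]-4,4,5,5-tetramethyl-1,3,2-dioxaborolane | COc1cc(B2OC(C)(C)C(C)(C)O2)cc(Br)c1Oc1ccc(Br)cc1Br | intermediate
15 | 1,5-dibromo-2-(2,4-dibromophenoxy)-3-methoxybenzene | COc1cc(Br)cc(Br)c1Oc1ccc(Br)cc1Br | intermediate
16 | 1,2,3-tribromo-4-(2,4-dibromophenoxy)-5-methoxybenzene | COc1cc(Br)c(Br)c(Br)c1Oc1ccc(Br)cc1Br | intermediate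
17 | 3,4,5-tribromo-2-(2,4-dibromophenoxy)phenol | Oc1cc(Br)c(Br)c(Br)c1Oc1ccc(Br)cc1Br | target

Total step count: 9
Longest linear sequence: 9 steps (1 to 17; phenol 5 enters at step 2)

Steps most likely to fail

Step 8. Positional selectivity may be poor: attack at C6, ortho to the methoxy group, could compete with attack at C4, which is para to it but flanked by two bromines, and the deactivated ring may react slowly. The fallback sets out from 15 and returns at 17. BBr3 in CH2Cl2 should cleave the methyl ether to 3,5-dibromo-2-(2,4-dibromophenoxy)phenol F1. Silylation with i-Pr3SiOTf and 2,6-lutidine should give [3,5-dibromo-2-(2,4-dibromophenoxy)phenoxy]tri(propan-2-yl)silane F2, in which the bulky silyl group physically blocks C6. Bromination with NBS in MeCN should then be confined to C4 and give [3,4,5-tribromo-2-(2,4-dibromophenoxy)phenoxy]tri(propan-2-yl)silane F3. n-Bu4NF in THF removes the silyl group and delivers the target 17.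

Step 3. Intermolecular aldol or Claisen condensation of the electrophilic aryloxy ketone may outrun ring closure, or the electron-rich enolate of the product may degrade before the quench. The fallback sets out from 5 and commercial cyclohexane-1,3-dione and returns at 7. Diazo transfer to the dione with 4-acetamidobenzenesulfonyl azide and Et3N in MeCN should give 2-diazocyclohexane-1,3-dione F4. Decomposition of this diazo compound with Rh2(OAc)4 (catalytic) in CH2Cl2 at reflux in the presence of 5 should insert the carbenoid into the phenolic O–H bond and give 7 directly, attaching the aryloxy group to a preformed ring.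

Step 5. Enolate formation may be incompletely regioselective, or the phenol, once formed, may be selenenylated or oxidised by the selenium by-products under the peroxide conditions. The fallback sets out from 8 and returns at 12. Bromination with PhNMe3Br3 in THF at 0 °C should give 3,6-dibromo-2-(2,4-dibromophenoxy)cyclohex-2-en-1-one F5. Dehydrobromination with Li2CO3 and LiBr in DMF at 120 °C, followed by tautomerisation, should then give phenol 12. A regioisomeric 4-bromo compound would lead to the same phenol.

Further compounds
F1 | step 8 | 3,5-dibromo-2-(2,4-dibromophenoxy)phenol | Oc1cc(Br)cc(Br)c1Oc1ccc(Br)cc1Br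
F2 | step 8 | [3,5-dibromo-2-(2,4-dibromophenoxy)phenoxy]tri(propan-2-yl)silane | CC(C)[Si](C(C)C)(C(C)C)Oc1cc(Br)cc(Br)c1Oc1ccc(Br)cc1Br
F3 | step 8 | [3,4,5-tribromo-2-(2,4-dibromophenoxy)phenoxy]tri(propan-2-yl)silane | CC(C)[Si](C(C)C)(C(C)C)Oc1cc(Br)c(Br)c(Br)c1Oc1ccc(Br)cc1Br
F4 | step 3 | 2-diazocyclohexane-1,3-dione | O=C1CCCC(=O)C1=[N+]=[N-]
F5 | step 5 | 3,6-dibromo-2-(2,4-dibromophenoxy)cyclohex-2-en-1-one (racemic) | O=C1C(Br)CCC(Br)=C1Oc1ccc(Br)cc1Br
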